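**Retrosynthetic overview**
1. Ar–CH2 bond and side-chain stereocentre together: sulcatone 1 is methylenated to the α-prenyl vinyl ketone 2, which takes up the C2-symmetric acetophenone 3 in a primary-amine-catalysed Friedel–Crafts conjugate addition/enantioselective protonation to give (R)-ketone 4.
2. Lavandulyl group: 4 → 5 (MOM on the remote phenol) → 6 (side-chain C=O converted to C=CH2).
3. Cα–Cβ bond: aldehyde 7 → bis-MOM aldehyde 8; 6 + 8 → (aldol 9) → chalcone 10 by Claisen–Schmidt condensation.
4. O1–C2 bond and the (2S) centre: organocatalytic oxa-Michael closure 10 → 11; MOM removal gives target 12, the (2S)-flavanone carrying the (2R)-lavandulyl group at C8.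
5. Ring order: rings A and B are bought as 3 and 7; ring C (the pyranone) is the only ring made and is closed in the penultimate step.

Assumption: catalyst preparation is not counted as a step, and only free species are numbered as intermediates (iminium ions, enamines, enolates and oxaphosphetanes are described in the Why lines instead).

**Step 1**
Reactants: 1 6-methylhept-5-en-2-one (sulcatone)
Product: 2 6-methyl-3-methylidenehept-5-en-2-one
Conditions: (CH2O)n (2 equiv), PhNHMe·CF3CO2H (1 equiv), THF, reflux, 6 h; distil, store cold over BHT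
Reagents that add atoms: paraformaldehyde (formaldehyde), C=O
Why: Mannich-type α-methylenation in which the more substituted, acid-favoured enol of 1 attacks the formaldehyde-derived iminium ion and β-elimination of the amine leaves the 1,1-disubstituted enone at C3, with no stereocentre formed.

**Step 2**
Reactants: 2 6-methyl-3-methylidenehept-5-en-2-one (1.0 equiv); 3 1-(2,6-dihydroxy-4-methoxyphenyl)ethan-1-one (1.5 equiv)
Product: 4 (3R)-3-[(3-acetyl-2,4-dihydroxy-6-methoxyphenyl)methyl]-6-methylhept-5-en-2-one
Conditions: N1,N1-diethyl-3,3-dimethylbutane-1,2-diamine·TfOH (20 mol %, the enantiomer that gives the (3R) product), 3-nitrobenzoic acid (20 mol %), CHCl3, 25 °C, 48 h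
Reagents that add atoms: none
Why: Proposed new method: the primary amine of the catalyst condenses with enone 2 to an α-substituted vinyl ketiminium ion, the electron-rich ring of 3 (C3 and C5 are equivalent, so only one regioisomer can form) adds through carbon to the terminal CH2 and rearomatises, and the resulting catalyst-bound enamine is protonated on one face by the neighbouring Et2NH+ arm acting as an intramolecular proton shuttle while the t-Bu group shields the other face, which sets the (R)-centre before hydrolysis releases 4; the closest known reaction type is the chiral primary–tertiary diamine-catalysed Friedel–Crafts conjugate addition/enantioselective enamine protonation of indoles with α-substituted acroleins and vinyl ketones, here carried over to a phenolic (acylphloroglucinol) carbon nucleophile.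

**Step 3**
Reactants: 4 (3R)-3-[(3-acetyl-2,4-dihydroxy-6-methoxyphenyl)methyl]-6-methylhept-5-en-2-one
Product: 5 (3R)-3-{[3-acetyl-2-hydroxy-6-methoxy-4-(methoxymethoxy)phenyl]methyl}-6-methylhept-5-en-2-one
Conditions: MOMCl (1.1 equiv), i-Pr2NEt (1.5 equiv), CH2Cl2, 0 °C, 2 h
Reagents that add atoms: chloromethyl methyl ether (MOMCl), COCCl
Why: MOM protection (Williamson-type O-alkylation) goes to the 4-OH, which has one ortho substituent, while the 2-OH is flanked by the branched side chain and the acetyl group; it stops at mono-protection because the last OH is locked in the hydrogen bond to the acetyl C=O, and the amine base is too weak to touch the α-stereocentre.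

**Step 4**
Reactants: 5 (3R)-3-{[3-acetyl-2-hydroxy-6-methoxy-4-(methoxymethoxy)phenyl]methyl}-6-methylhept-5-en-2-one
Product: 6 1-{2-hydroxy-4-methoxy-6-(methoxymethoxy)-3-[(2R)-5-methyl-2-(prop-1-en-2-yl)hex-4-en-1-yl]phenyl}ethan-1-one
Conditions: Ph3PCH3Br (3.5 equiv), KOtBu (3.3 equiv), THF, 0 → 20 °C, 3 h
Reagents that add atoms: methyltriphenylphosphonium bromide, C[P+](c1ccccc1)(c1ccccc1)c1ccccc1.[Br-]
Why: Wittig methylenation takes the aliphatic methyl ketone only, because the aryl ketone is di-ortho-substituted and conjugated with the phenoxide formed in the flask, and at 0–20 °C ylide addition outruns enolisation so the (R)-centre passes unchanged into the lavandulyl group.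

**Step 5**
Reactants: 7 2,5-dihydroxybenzaldehyde
Product: 8 2,5-bis(methoxymethoxy)benzaldehyde
Conditions: MOMCl (3 equiv), i-Pr2NEt (4 equiv), CH2Cl2, 0 → 40 °C, 12 h
Reagents that add atoms: chloromethyl methyl ether (MOMCl), COCCl
Why: Standard double MOM protection of a hydroquinone, with excess reagent and gentle heating to overcome the chelated 2-OH.

**Step 6**
Reactants: 6 1-{2-hydroxy-4-methoxy-6-(methoxymethoxy)-3-[(2R)-5-methyl-2-(prop-1-en-2-yl)hex-4-en-1-yl]phenyl}ethan-1-one; 8 2,5-bis(methoxymethoxy)benzaldehyde (1.2 equiv)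
Product: 10 (2E)-3-[2,5-bis(methoxymethoxy)phenyl]-1-{2-hydroxy-4-methoxy-6-(methoxymethoxy)-3-[(2R)-5-methyl-2-(prop-1-en-2-yl)hex-4-en-1-yl]phenyl}prop-2-en-1-one, via aldol adduct 9 (not isolated)
Conditions: KOH (10 equiv, 40% aq), EtOH, 0 → 20 °C, 36 h, Ar; then 1 M HCl to pH 5 at 0 °C
Reagents that add atoms: none
Why: Claisen–Schmidt condensation in which the potassium enolate of the aryl methyl ketone adds to the non-enolisable aldehyde and E1cB loss of water from aldol 9 gives the conjugated (E)-enone, while the lavandulyl centre carries no acidic hydrogen and is untouched.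

**Step 7**
Reactants: 10 the (E)-chalcone from step 6
Product: 11 (2S)-2-[2,5-bis(methoxymethoxy)phenyl]-7-methoxy-5-(methoxymethoxy)-8-[(2R)-5-methyl-2-(prop-1-en-2-yl)hex-4-en-1-yl]-2,3-dihydro-4H-chromen-4-one
Conditions: 1-[3,5-bis(trifluoromethyl)phenyl]-3-(9-epi-6′-methoxycinchonan-9-yl)thiourea (20 mol %, quinidine- or quinine-derived, whichever delivers the (2S)-flavanone), toluene, 20 °C, 72 h
Reagents that add atoms: none
Why: Organocatalytic intramolecular oxa-Michael addition (6-endo-trig) in which the thiourea binds the enone carbonyl and the quinuclidine nitrogen activates the only free phenol, so the phenoxide is delivered to one diastereotopic face of the β-carbon and closes ring C as (2S) under catalyst control, the remote (R)-centre being a spectator.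

**Step 8**
Reactants: 11 the tris-MOM flavanone from step 7
Product: 12 (2S)-2-(2,5-dihydroxyphenyl)-5-hydroxy-7-methoxy-8-[(2R)-5-methyl-2-(prop-1-en-2-yl)hex-4-en-1-yl]-2,3-dihydro-4H-chromen-4-one (target)
Conditions: 3 M aq HCl–MeOH 1:9, 40 °C, 4 h
Reagents that add atoms: none
Why: Acid-catalysed transacetalisation of the three aryl MOM ethers to dimethoxymethane; under this dilute acid the flavanone C2 is configurationally stable, and no free phenol sits ortho to the lavandulyl group, so chroman formation cannot compete.

**Compound list**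
1 | 6-methylhept-5-en-2-one (sulcatone) | CC(=O)CCC=C(C)C | starting material
2 | 6-methyl-3-methylidenehept-5-en-2-one | CC(=O)C(=C)CC=C(C)C | intermediate
3 | 1-(2,6-dihydroxy-4-methoxyphenyl)ethan-1-one | CC(=O)c1c(O)cc(OC)cc1O | starting material
4 | (3R)-3-[(3-acetyl-2,4-dihydroxy-6-methoxyphenyl)methyl]-6-methylhept-5-en-2-one | CC(=O)[C@H](CC=C(C)C)Cc1c(O)c(C(C)=O)c(O)cc1OC | intermediate
5 | (3R)-3-{[3-acetyl-2-hydroxy-6-methoxy-4-(methoxymethoxy)phenyl]methyl}-6-methylhept-5-en-2-one | CC(=O)[C@H](CC=C(C)C)Cc1c(O)c(C(C)=O)c(OCOC)cc1OC | intermediate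
6 | 1-{2-hydroxy-4-methoxy-6-(methoxymethoxy)-3-[(2R)-5-methyl-2-(prop-1-en-2-yl)hex-4-en-1-yl]phenyl}ethan-1-one | C=C(C)[C@H](CC=C(C)C)Cc1c(O)c(C(C)=O)c(OCOC)cc1OC | intermediate
7 | 2,5-dihydroxybenzaldehyde | O=Cc1cc(O)ccc1O | starting material
8 | 2,5-bis(methoxymethoxy)benzaldehyde | O=Cc1cc(OCOC)ccc1OCOC | intermediate
9 | 3-[2,5-bis(methoxymethoxy)phenyl]-3-hydroxy-1-{2-hydroxy-4-methoxy-6-(methoxymethoxy)-3-[(2R)-5-methyl-2-(prop-1-en-2-yl)hex-4-en-1-yl]phenyl}propan-1-one (aldol adduct, both carbinol epimers, not isolated) | C=C(C)[C@H](CC=C(C)C)Cc1c(O)c(C(=O)CC(O)c2cc(OCOC)ccc2OCOC)c(OCOC)cc1OC | intermediate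
10 | (2E)-3-[2,5-bis(methoxymethoxy)phenyl]-1-{2-hydroxy-4-methoxy-6-(methoxymethoxy)-3-[(2R)-5-methyl-2-(prop-1-en-2-yl)hex-4-en-1-yl]phenyl}prop-2-en-1-one | C=C(C)[C@H](CC=C(C)C)Cc1c(O)c(C(=O)/C=C/c2cc(OCOC)ccc2OCOC)c(OCOC)cc1OC | intermediate
11 | (2S)-2-[2,5-bis(methoxymethoxy)phenyl]-7-methoxy-5-(methoxymethoxy)-8-[(2R)-5-methyl-2-(prop-1-en-2-yl)hex-4-en-1-yl]-2,3-dihydro-4H-chromen-4-one | C=C(C)[C@H](CC=C(C)C)Cc1c(OC)cc(OCOC)c2c1O[C@H](c1cc(OCOC)ccc1OCOC)CC2=O | intermediate
12 | (2S)-2-(2,5-dihydroxyphenyl)-5-hydroxy-7-methoxy-8-[(2R)-5-methyl-2-(prop-1-en-2-yl)hex-4-en-1-yl]-2,3-dihydro-4H-chromen-4-one | C=C(C)[C@H](CC=C(C)C)Cc1c(OC)cc(O)c2c1O[C@H](c1cc(O)ccc1O)CC2=O | target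

**Totals**
Total step count: 8. Longest linear sequence: 7 steps (1, 2, 3, 4, 6, 7, 8); step 5 is the one-step side branch.

**Three steps most likely to fail**

Step 2 (the proposed new reaction) is the main risk.
- The ketiminium ion may be too weak an electrophile for the acyl-deactivated phenol.
- The primary amine may be tied up as a Schiff base with the acetyl group of 3.
- A second alkylation at C5 is possible, which is why 3 is used in excess.
- The ee may be eroded by an uncatalysed background addition or by re-enamination of 4.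
- The sense of induction is to be established on the first run; either enantiomer of the catalyst can be made from the corresponding tert-leucine.

Fallback with known chemistry, setting out from 2 and 3 and coming back at 4: the same C–C bond is made without stereocontrol by ordinary base-mediated Michael C-alkylation of the acylphloroglucinol (Et3N 0.5 equiv, toluene, 60 °C). This gives racemic 3-[(3-acetyl-2,4-dihydroxy-6-methoxyphenyl)methyl]-6-methylhept-5-en-2-one F1. F1 is resolved by preparative supercritical-fluid chromatography on an amylose tris(3,5-dimethylphenylcarbamate) phase, and the (R)-enantiomer is 4. The unwanted (3S)-3-[(3-acetyl-2,4-dihydroxy-6-methoxyphenyl)methyl]-6-methylhept-5-en-2-one F2 is racemised back to F1 with DBU in toluene at 60 °C and recycled.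

Step 4 can fail in two ways. The basic ylide may partly enolise the α-branched ketone and lower the ee of the lavandulyl centre. The substrate may also react slowly as its phenoxide; 4 and 5 can sit partly in their closed hemiketal tautomeric form, which base reopens.

Fallback, setting out from 5 and coming back at 6: a non-basic organocerium addition followed by Peterson elimination. Me3SiCH2Li–CeCl3 (3 equiv, THF, −78 °C) adds only to the aliphatic ketone and gives the β-hydroxysilane (3R)-3-{[3-acetyl-2-hydroxy-6-methoxy-4-(methoxymethoxy)phenyl]methyl}-2,6-dimethyl-1-(trimethylsilyl)hept-5-en-2-ol F3 as both carbinol epimers. KH (THF, 20 °C) then induces syn-elimination of the silanolate and delivers 6 with no enolisable ketone left.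

Step 7 may give only modest selectivity at C2. The attacking OH is flanked by the lavandulyl group and the enone is twisted by the 6′-OMOM group. Slow retro-Michael reversal can erode selectivity further, and the C2 epimers are hard to separate on silica. The step is written for the thiourea pseudoenantiomer that gives 11 from this substrate.

Fallback, setting out from 10 and coming back at 11: thermodynamic, non-selective ring closure with NaOAc in refluxing EtOH gives 11 together with (2R)-2-[2,5-bis(methoxymethoxy)phenyl]-7-methoxy-5-(methoxymethoxy)-8-[(2R)-5-methyl-2-(prop-1-en-2-yl)hex-4-en-1-yl]-2,3-dihydro-4H-chromen-4-one F4 in about 1:1 ratio. The two C2 epimers are diastereomers and are separated by preparative HPLC on a chiral stationary phase. F4 is reopened to chalcone 10 with KOH in EtOH and recycled.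

**Further compounds**
F1 | step 2 | racemic 3-[(3-acetyl-2,4-dihydroxy-6-methoxyphenyl)methyl]-6-methylhept-5-en-2-one | CC(=O)C(CC=C(C)C)Cc1c(O)c(C(C)=O)c(O)cc1OC
F2 | step 2 | (3S)-3-[(3-acetyl-2,4-dihydroxy-6-methoxyphenyl)methyl]-6-methylhept-5-en-2-one | CC(=O)[C@@H](CC=C(C)C)Cc1c(O)c(C(C)=O)c(O)cc1OC
F3 | step 4 | (3R)-3-{[3-acetyl-2-hydroxy-6-methoxy-4-(methoxymethoxy)phenyl]methyl}-2,6-dimethyl-1-(trimethylsilyl)hept-5-en-2-ol (both carbinol epimers) | C[Si](C)(C)CC(C)(O)[C@H](CC=C(C)C)Cc1c(O)c(C(C)=O)c(OCOC)cc1OC
F4 | step 7 | (2R)-2-[2,5-bis(methoxymethoxy)phenyl]-7-methoxy-5-(methoxymethoxy)-8-[(2R)-5-methyl-2-(prop-1-en-2-yl)hex-4-en-1-yl]-2,3-dihydro-4H-chromen-4-one | C=C(C)[C@H](CC=C(C)C)Cc1c(OC)cc(OCOC)c2c1O[C@@H](c1cc(OCOC)ccc1OCOC)CC2=O
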